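## Retrosynthetic overview

1. Hypholomine B is the oxidative [3+2] dimer of hispidin, as in its presumed biosynthesis: cut the dihydrofuran at C3–C3a and O1–C2 to give two identical styrylpyranone units.
2. The dimerisation is run on the catechol-silylated monomer with a chiral trivalent-iron phosphate catalyst, so one step forms the ring and both stereocentres, (2S,3S)-trans. Global desilylation ends the route.
3. The monomer is cut at the styryl C=C (vinylogous aldol, then dehydration) into triacetic acid lactone and silylated protocatechualdehyde.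
4. Ring order: both pyranone rings are bought ready-made in triacetic acid lactone. The dihydrofuran is the only ring built, in the penultimate step.

Assumption: Fe(TRIP)3 is Fe(C50H56O4P)3, trivalent iron with three 3,3'-bis(2,4,6-triisopropylphenyl)-1,1'-binaphthyl-2,2'-diyl phosphate ligands (from Fe(ClO4)3 and 3 equiv of the sodium phosphate); the route is written for the ligand enantiomer that gives the (2S,3S) product, and chiral HPLC/ECD analysis of 7 settles the choice.

## Route

Step 1
Reactants: 1 protocatechualdehyde (3,4-dihydroxybenzaldehyde)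
Product: 2 bis-TBS aldehyde [3,4-bis(tert-butyldimethylsilyloxy)benzaldehyde]
Conditions: TBSCl (2.3 equiv), imidazole (5 equiv), DMF, 0 °C to rt
Reagents that add atoms: tert-butyldimethylsilyl chloride (TBSCl), CC(C)(C)[Si](C)(C)Cl
Why: Imidazole-promoted O-silylation of both phenols masks the catechol against the strong base of step 2 and against one-electron oxidation in step 3; no stereocentre is formed.

Step 2
Reactants: 3 triacetic acid lactone (4-hydroxy-6-methyl-2H-pyran-2-one); 2 bis-TBS aldehyde
Product: 6 bis-TBS hispidin [6-{(E)-2-[3,4-bis(tert-butyldimethylsilyloxy)phenyl]ethenyl}-4-hydroxy-2H-pyran-2-one], via dilithio dianion 4 (not isolated), via aldol adduct 5 (not isolated)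
Conditions: 3 (1.3 equiv), LiN(iPr)2 (2.6 equiv), THF/DMPU, −78 °C; then 2, −78 to −20 °C; 1 M HCl quench (pH 3); crude 5, CSA (10 mol %), PhMe (0.02 M), 60 °C
Reagents that add atoms: none
Why: Vinylogous aldol addition of the O,C-dianion of 3 through its 6-CH2 terminus to the non-enolisable aldehyde, followed by acid-catalysed E1 dehydration through the p-silyloxybenzyl cation, gives the fully conjugated (E)-styrylpyranone (thermodynamic geometry); the carbinol centre of 5 is racemic and is destroyed.

Step 3
Reactants: 6 bis-TBS hispidin (two molecules)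
Product: 7 tetra-TBS hypholomine B [(2S,3S)-2-[3,4-bis(tert-butyldimethylsilyloxy)phenyl]-6-{(E)-2-[3,4-bis(tert-butyldimethylsilyloxy)phenyl]ethenyl}-3-(4-hydroxy-2-oxo-2H-pyran-6-yl)-2,3-dihydro-4H-furo[3,2-c]pyran-4-one; H-2 and H-3 trans]
Conditions: Fe(TRIP)3 (5 mol %, using the TRIP enantiomer that leads to (2S,3S)-7), t-BuOOt-Bu (0.33 equiv), ClCH2CH2Cl/HFIP 1:1 (0.1 M), Ar, 0 °C to rt; stopped at about 60% conversion, recovered 6 recycled; ee of 7 raised by recrystallisation if needed
Reagents that add atoms: none
Why: Proposed new method: the acidic 4-OH of 6 (pKa about 5) displaces one phosphate to give an iron pyronate, peroxide-driven one-electron oxidation turns it into an iron-bound electrophilic C3 radical, and this adds inside the binaphthyl phosphate pocket to the alkene carbon next to the pyranone of a second molecule of 6 (the electron-rich end of the push–pull styryl unit, held by a hydrogen bond from its own 4-OH to a phosphate P=O), which sets C3 as S; the resulting p-silyloxybenzyl radical is oxidised by trivalent iron to the cation and captured by the pyranone O4 anti to the new C3 substituent, so C2 follows as S in the thermodynamically preferred trans ring (a cis isomer can re-ionise and correct itself); this is a radical–polar oxidative [3+2] annulation, and the closest known reaction types are the racemic Mn(OAc)3-, (NH4)2Ce(NO3)6- or Fe(ClO4)3-mediated [3+2] annulation of 4-hydroxy-2-pyranones and other 1,3-dicarbonyls with styrenes, the FeCl3/peroxide oxidative phenol–alkene [3+2] coupling to dihydrobenzofurans, and the enantioselective oxidative coupling of 2-naphthols with iron tris(binaphthyl phosphate) catalysts.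

Step 4
Reactants: 7 tetra-TBS hypholomine B
Product: 8 hypholomine B [(2S,3S)-2-(3,4-dihydroxyphenyl)-6-[(E)-2-(3,4-dihydroxyphenyl)ethenyl]-3-(4-hydroxy-2-oxo-2H-pyran-6-yl)-2,3-dihydro-4H-furo[3,2-c]pyran-4-one]
Conditions: Et3N·3HF (12 equiv), THF (degassed), Ar, 0 °C to rt; pH 5 buffer work-up; Sephadex LH-20 (MeOH)
Reagents that add atoms: none
Why: Fluoride-driven Si–O cleavage (desilylation) of the four aryl silyl ethers under weakly acidic conditions generates no phenoxide, so the p-hydroxybenzylic ether is not opened through a quinone methide and C2 and C3 stay (2S,3S).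

## Compound list

1 | protocatechualdehyde (3,4-dihydroxybenzaldehyde) | O=Cc1ccc(O)c(O)c1 | starting material
2 | bis-TBS aldehyde, 3,4-bis(tert-butyldimethylsilyloxy)benzaldehyde | O=Cc1ccc(O[Si](C)(C)C(C)(C)C)c(O[Si](C)(C)C(C)(C)C)c1 | intermediate
3 | triacetic acid lactone, 4-hydroxy-6-methyl-2H-pyran-2-one | Cc1cc(O)cc(=O)o1 | starting material
4 | dilithio dianion of 3, lithium 6-(lithiomethyl)-2-oxo-2H-pyran-4-olate | [Li+].[Li+].[CH2-]c1cc([O-])cc(=O)o1 | intermediate
5 | aldol adduct, racemic 6-{2-[3,4-bis(tert-butyldimethylsilyloxy)phenyl]-2-hydroxyethyl}-4-hydroxy-2H-pyran-2-one | O=c1cc(O)cc(CC(O)c2ccc(O[Si](C)(C)C(C)(C)C)c(O[Si](C)(C)C(C)(C)C)c2)o1 | intermediate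
6 | bis-TBS hispidin, 6-{(E)-2-[3,4-bis(tert-butyldimethylsilyloxy)phenyl]ethenyl}-4-hydroxy-2H-pyran-2-one | O=c1cc(O)cc(/C=C/c2ccc(O[Si](C)(C)C(C)(C)C)c(O[Si](C)(C)C(C)(C)C)c2)o1 | intermediate
7 | tetra-TBS hypholomine B, (2S,3S)-trans, all four catechol oxygens silylated | O=c1cc(O)cc([C@H]2c3c(cc(/C=C/c4ccc(O[Si](C)(C)C(C)(C)C)c(O[Si](C)(C)C(C)(C)C)c4)oc3=O)O[C@@H]2c2ccc(O[Si](C)(C)C(C)(C)C)c(O[Si](C)(C)C(C)(C)C)c2)o1 | intermediate
8 | hypholomine B, (2S,3S)-trans | O=c1cc(O)cc([C@H]2c3c(cc(/C=C/c4ccc(O)c(O)c4)oc3=O)O[C@@H]2c2ccc(O)c(O)c2)o1 | target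

## Step count and risks

Total step count: 4. Longest linear sequence: 4 steps (1 → 2 → 6 → 7 → 8; 3 enters at step 2).

Steps most likely to fail:

Step 3 (asymmetric oxidative dimerisation). This is an untested catalytic asymmetric reaction. Possible problems are low ee, trimer formation because 7 still carries a free hydroxypyranone and a styryl unit, acid-catalysed hydroalkylation of the alkene in HFIP, and a minor amount of ring closure through the lactone carbonyl oxygen. The fallback sets out from 6 and comes back at 7. It gives up catalyst control for a racemic coupling followed by resolution. 6 is treated with Mn(OAc)3·2H2O (1.1 equiv) in AcOH at 40 °C under argon, the established racemic oxidative [3+2] annulation of hydroxypyranones with styrenes. This gives the trans dimer as the racemate, that is 7 together with its enantiomer ent-7 F1. The two are separated by preparative chiral SFC on an amylose tris(3,5-dimethylphenylcarbamate) phase, which delivers 7; F1 is discarded.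

Step 2 (dianion aldol and dehydration). The lithium dianion is poorly soluble. During the acid dehydration the benzylic cation may also alkylate C3 of a second pyranone, and some silyl ether may be lost. The fallback sets out from 2 and comes back at 6. It builds the pyranone ring by a polyketide-type lactonisation instead of buying it. 2 is olefinated with Ph3P=CHC(O)N(OMe)Me (PhMe, 80 °C) to the (E)-cinnamoyl Weinreb amide F2. The lithium dienolate of 2,2,6-trimethyl-4H-1,3-dioxin-4-one (LiN(SiMe3)2, THF, −78 °C) is acylated by F2 to give the dioxinone ketone F3. Heating F3 in toluene at 110 °C expels acetone, and the acylketene closes onto the enolised styryl ketone to give 6 under neutral conditions.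

Step 4 (global desilylation of the dimer). Once the para-phenol is free, the benzylic C2–O bond can open through a quinone methide, the free catechols are air-sensitive, and four silyl ethers must all come off. The fallback sets out from 6 and comes back at 8. It removes the protecting groups before the ring is made. 6 is desilylated with KHF2 in MeOH at rt to hispidin F4, a robust compound. F4 is dimerised as the free polyphenol with horseradish peroxidase and H2O2 in acetone/phosphate buffer (pH 6). This phenoxyl-radical coupling is known to give hypholomine B among the dimers, here as the racemate, that is 8 together with ent-8 F5. Reversed-phase and then chiral preparative HPLC gives 8.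

## Further compounds

F1 | step 3 | ent-7, (2R,3R)-enantiomer of tetra-TBS hypholomine B | O=c1cc(O)cc([C@@H]2c3c(cc(/C=C/c4ccc(O[Si](C)(C)C(C)(C)C)c(O[Si](C)(C)C(C)(C)C)c4)oc3=O)O[C@H]2c2ccc(O[Si](C)(C)C(C)(C)C)c(O[Si](C)(C)C(C)(C)C)c2)o1
F2 | step 2 | (E)-3-[3,4-bis(tert-butyldimethylsilyloxy)phenyl]-N-methoxy-N-methylprop-2-enamide | CON(C)C(=O)/C=C/c1ccc(O[Si](C)(C)C(C)(C)C)c(O[Si](C)(C)C(C)(C)C)c1
F3 | step 2 | 6-{(E)-4-[3,4-bis(tert-butyldimethylsilyloxy)phenyl]-2-oxobut-3-en-1-yl}-2,2-dimethyl-4H-1,3-dioxin-4-one | CC1(C)OC(=O)C=C(CC(=O)/C=C/c2ccc(O[Si](C)(C)C(C)(C)C)c(O[Si](C)(C)C(C)(C)C)c2)O1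
F4 | step 4 | hispidin, 6-[(E)-2-(3,4-dihydroxyphenyl)ethenyl]-4-hydroxy-2H-pyran-2-one | O=c1cc(O)cc(/C=C/c2ccc(O)c(O)c2)o1
F5 | step 4 | ent-8, (2R,3R)-hypholomine B | O=c1cc(O)cc([C@@H]2c3c(cc(/C=C/c4ccc(O)c(O)c4)oc3=O)O[C@H]2c2ccc(O)c(O)c2)o1
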